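The constants used here belong to no real substance; the flask was simulated.

1. A neighbour flask takes 0.360 equiv of coupling partner and this flask takes 0.600 equiv, so one reckoning has to serve both.

substrate 2.0 M; coupling partner 0.600 equiv; time 1.0 h

    substrate + tight pair → side product (k1 = 6.46 × 10⁻⁴ M⁻¹ s⁻¹)
    substrate + target ⇌ idle adduct, settled at all times (K2 = 16 M⁻¹)
    coupling partner + tight pair → target (k3 = 166 M⁻¹ s⁻¹)
    tight pair ⇌ loose pair (K4 = 3.2, k4 = 0.170 s⁻¹)
    substrate ⇌ tight pair (K5 = 0.058, k5 = 0.00260 s⁻¹)
    coupling partner + loose pair → isomer of the product (k6 = 80.9 M⁻¹ s⁻¹)

1. at 1.0 h, what has stopped the reaction, if anything has (it is still moving / the coupling partner has run out first / forward and back rates have come level / all of the substrate has reacted)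
2. amount of target at 1.0 h, in percent of the substrate charged
3. amount of target if the flask were left three thousand times as long, in percent of the substrate charged

- in percentages every species weighs as the substrate in it: one side product or idle adduct counts as two
- for target the idle adduct is counted in
- in an amount of target, one idle adduct counts as one target
- the reaction counts as stopped when no species that holds the substrate changes by six tenths of a point or more over the second half of the time
- run time (flask): 1.0 h

2. Tight pair has two exits: coupling partner captures it to target, or it opens to loose pair. At the start, capture runs 1170 times as fast as opening; this is the capture ratio, and it falls as coupling partner is consumed.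

3. First extreme: no opening at all. Each coupling partner then makes one target, and coupling partner is the limiting reagent, its charge being smaller than that of substrate. The ceiling for target is 60.0 % of the substrate charged.

4. Second extreme: tight pair and loose pair held at balance throughout. Coupling partner then divides between the two pairs, target taking 39.1 % of it, which gives 23.5 % of the substrate charged.

5. This flask starts with capture far ahead of opening, so this reckoning places it close to the first extreme. Taking one part in the starting capture ratio off the ceiling, this reckoning commits to 59.9 % of target.

6. The forward half-life of substrate by its step to tight pair alone, 0.074 h, is short beside the run, although the idle adduct holds free substrate back, with 32 as the binding measure at the start. This reckoning expects coupling partner, charged at 0.600 equiv, to run out first, but gives no time for it. Each target takes one coupling partner, so the long-run amount is bounded by the ceiling: 60.0 %.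

7. The forecast says: the coupling partner has run out first, with target 59.7 % at the asked time and 59.7 % in the long run, the tight pair being “trapped almost entirely by the coupling partner”. Its target lies 0.25 percentage points below this reckoning.

8. The simulation gives: the coupling partner has run out first, with 0 % of coupling partner left at 1.00 h, target 59.7 %, and 59.7 % in the long run.

At 0.0495 h the capture ratio of this flask, taken against the forward opening alone, stood at 580, down from 1170 at the start, and this flask used coupling partner 580 times as fast for target as for isomer of the product; at 1.00 h the isomer stood at 0.315 % against target 59.7 %. The neighbour flask with 0.360 equiv of coupling partner starts at a capture ratio of 703 with a ceiling of 36.0 %, and at 1.00 h it holds isomer 0.260 % beside target 35.7 %.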